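The runs were computed for an exercise; the scatter is artificial.

The unit here is the fraction of one hand's own charge, so a reading counts double: at 40.0 min the teal run reads 0.612 of the left-handed substrate and 0.282 of the right-handed substrate as product.

| setting | teal | red | flask |
|---|---|---|---|
| left-handed substrate | 0.34 M | 0.75 M | 0.50 M |
| right-handed substrate | 0.34 M | 0.75 M | 0.50 M |
| reagent | 1 M | 1 M | 1.00 M |
| remark | run made earlier | run made earlier |  |
| time |  |  | 1.0 h |

- teal (time / min: left-handed product / %, right-handed product / %): 3.00: 8.5, 2.5; 10.0: 16.9, 7.1; 15.0: 21.6, 9.6; 25.0: 25.5, 10.8; 40.0: 30.6, 14.1
- red (time / min: left-handed product / %, right-handed product / %): 3.00: 8.6, 1.6; 10.0: 16.2, 5.9; 15.0: 19.8, 8.7; 25.0: 21.6, 10.6; 40.0: 24.8, 11.5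

(scatter of a reading: 1 percentage point)

- reagent is single-handed; left-handed substrate and right-handed substrate are mirror images of each other, charged as a racemate, each of them at the stated concentration
- an excess is the difference of the two amounts in percent of their sum
- an excess is below zero if the other one leads
- the handed part of reagent does not stay in what it makes, so the products of the two hands are mirror images too

1. left-handed product and right-handed product together, in percent of the left-handed substrate and right-handed substrate charged together, at 1.0 h
2. excess of left-handed product over right-handed product in the product at 1.0 h
3. whether the exchange between left-handed substrate and right-handed substrate keeps pace with the reaction: how far the product's excess at 1.0 h gets from its value without exchange to its value with instant exchange (above 80% keeps pace, below 20% hardly takes part, else lags behind)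

Both hands meet the same reagent at each moment, so while each hand runs down on its own and however the reagent fades, the reagent drops out of one quotient: the logarithm of the fraction of left-handed substrate not yet turned into product over the same logarithm for the right-handed. At the last readings this quotient reads 2.86 in teal and 2.62 in red, and their mean, 2.74, is taken as a reading of the selectivity factor s. The same mean at 10.0 min reads 2.91.

Two versions of the flask can be solved in the head. Without exchange, each hand runs down on its own, s stays frozen, and the product's excess sinks as conversion rises. With instant exchange, the substrates stay equal and the excess stands at 46.5% at any conversion. The last readings give 36.9% in teal and 36.6% in red, less than that value, so this reckoning places the flask near the first version.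

For the left-handed logarithmic loss at 1.0 h, a rough estimate of my own adds to each run's last value its gain from 25.0 min to 40.0 min once more, to stand for the 20.0 min still to come, giving 1.18 in teal and 0.805 in red, and a straight line in the charge places the flask between them at 1.03. This estimate turns 0.644 of the left-handed and 0.314 of the right-handed substrate into product, which makes 47.9% product with an excess of 34.4%.

The forecast, citing “plain kinetic resolution”, gives 42.5% (39% to 46%), an excess of 37% (33% to 41%) and "hardly takes part", its yield being lower than the one reckoned here.

The flask gives 46.5% with an excess of 35.1%, and the exchange hardly takes part: the excess gets 12% of the way from its value without exchange to its value with instant exchange.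

    reagent + left-handed substrate → left-handed product (k = 0.0850 M⁻¹ min⁻¹)
    reagent + right-handed substrate → right-handed product (k = 0.0320 M⁻¹ min⁻¹)
    2 reagent → homo dimer (k = 0.0560 M⁻¹ min⁻¹)
    left-handed substrate ⇌ achiral form (K = 0.0690, k = 0.00770 min⁻¹)
    right-handed substrate ⇌ achiral form (K = 0.0690, k = 0.00770 min⁻¹)
    reagent ⇌ dormant form (K = 0.600, k = 0.110 min⁻¹)

With left-handed product at 31.4% at 1.00 h, s gives 15.1% right-handed product, and the flask holds 15.1%. In the neighbouring flask charged with 2.5 M of reagent, left-handed product stands at 42.5% at 1.00 h, s gives 25.0% right-handed product, and that flask holds 24.0%.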